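**Strategy.** The γ-lactone is disconnected at C2–C3 (lactone: C1 carbonyl, C2 methylene; dioxane carbons: C3 peroxy methine, C4 methyl carbinol carbon, C5 methylene, C6 methyl/hexadecyl peroxy carbon). A rhodium carbene generated from a diazoacetate on the C4 oxygen lies 1,5 to the C3–H bond, which is activated by the adjacent peroxide oxygen of the 1,2-dioxane ring. Insertion forms the C2–C3 bond, closes the lactone ring cis-fused and sets C3 in one operation, giving the target directly. The precursor is (4S,6R)-6-hexadecyl-4,6-dimethyl-1,2-dioxan-4-yl diazoacetate; its C4 centre comes from (R)-2-methylglycidol and its C6 centre from a syn-selective peroxycarbenium allylation.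

Key step: step 11

Remark: the locants of the overview are used throughout (peroxide O1 on C6, O2 on C3), also where systematic rules would number a ring the other way. The target is 3S,4S,6R, with lactone ring and hexadecyl chain on one face and both methyl groups on the other. The ketal carbon C6 of 6, 7 and 8 is an epimer mixture that converges in cation 10.

**Step 1**
Reactants: 1 (R)-2-methylglycidol; 2 isopropenylmagnesium bromide
Product: 3 (2S)-2,4-dimethylpent-4-ene-1,2-diol
Conditions: 2 (2.5 equiv), CuI (10 mol%), THF, −30 → 0 °C; aqueous work-up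
Reagents that add atoms: none
Why: Copper-catalysed SN2 opening of the epoxide by the Grignard reagent at its unsubstituted CH2 (the hydroxyl consumes one equivalent); no bond at the quaternary carbinol carbon is broken, so the centre of 1 becomes C4 unchanged.

**Step 2**
Reactants: 3 (2S)-2,4-dimethylpent-4-ene-1,2-diol
Product: 5 (2S)-2-methyl-2-(2-methylprop-2-en-1-yl)oxirane, via primary monotosylate 4 (not isolated)
Conditions: NaH (2.2 equiv), THF, 0 °C; N-tosylimidazole (1.05 equiv), 0 °C → rt
Reagents that add atoms: none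
Why: One-pot diol-to-epoxide conversion: the primary alkoxide is sulfonylated selectively and the neighbouring tertiary alkoxide displaces the tosylate at the primary carbon (intramolecular Williamson reaction, 3-exo-tet), so the stereocentre keeps its configuration.

**Step 3**
Reactants: 5 (2S)-2-methyl-2-(2-methylprop-2-en-1-yl)oxirane
Product: 7 (4S)-6-methoxy-4,6-dimethyl-1,2-dioxan-4-ol (C6 epimers), via hydroperoxy ketal 6 (not isolated)
Conditions: O3, CH2Cl2/MeOH (4:1), −78 °C; N2 purge; then K2CO3 (0.2 equiv), MeOH, 0 °C → rt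
Reagents that add atoms: ozone [O-][O+]=O; methanol CO
Why: Ozonolysis in methanol (Criegee mechanism) traps the ketone O-oxide of the 1,1-disubstituted alkene as the α-methoxy hydroperoxide, whose peroxy anion then opens the 2,2-disubstituted epoxide by SN2 attack at the unhindered CH2 (6-endo closure, the 5-exo carbon being quaternary) to give the dioxane with C4 untouched.

**Step 4**
Reactants: 7 (4S)-6-methoxy-4,6-dimethyl-1,2-dioxan-4-ol
Product: 8 (4S)-6-methoxy-4,6-dimethyl-4-(triethylsilyloxy)-1,2-dioxane (C6 epimers)
Conditions: TESCl, imidazole, DMAP (cat.), DMF, rt → 40 °C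
Reagents that add atoms: chlorotriethylsilane CC[Si](Cl)(CC)CC
Why: Silyl ether formation on the tertiary alcohol under mildly basic conditions that leave the peroxy ketal intact; a non-participating ether of moderate size is wanted for the facial control in step 5.

**Step 5**
Reactants: 8 (4S)-6-methoxy-4,6-dimethyl-4-(triethylsilyloxy)-1,2-dioxane; 9 allyltrimethylsilane
Product: 11 (4S,6R)-6-allyl-4,6-dimethyl-4-(triethylsilyloxy)-1,2-dioxane, via peroxycarbenium ion 10 (not isolated)
Conditions: 9 (3 equiv), SnCl4 (1.1 equiv), CH2Cl2, −78 °C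
Reagents that add atoms: none
Why: Hosomi–Sakurai-type allylation of a peroxy ketal: SnCl4 ionises the C6–OMe bond and the allylsilane traps the peroxycarbenium ion, whose half-chair should carry the C4 silyloxy group pseudoaxial (the electrostatic preference of alkoxy groups in six-membered oxocarbenium-type ions) and the C4 methyl pseudoequatorial, so that chair-like axial attack enters on the face of the C4 oxygen and sets C6 as R.

**Step 6**
Reactants: 11 (4S,6R)-6-allyl-4,6-dimethyl-4-(triethylsilyloxy)-1,2-dioxane; 12 1-pentadecene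
Product: 13 (4S,6R)-6-(hexadec-2-en-1-yl)-4,6-dimethyl-4-(triethylsilyloxy)-1,2-dioxane (E/Z mixture)
Conditions: 12 (4 equiv), Hoveyda–Grubbs II (5 mol%), CH2Cl2, 40 °C
Reagents that add atoms: none
Why: Olefin cross-metathesis of two terminal alkenes with the cheap partner in excess; dialkyl peroxides are tolerated by ruthenium alkylidenes, the phosphine-free catalyst carries no reductant for the O–O bond, and the alkene geometry is irrelevant because the double bond is saturated next.

**Step 7**
Reactants: 13 (4S,6R)-6-(hexadec-2-en-1-yl)-4,6-dimethyl-4-(triethylsilyloxy)-1,2-dioxane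
Product: 14 (4S,6R)-6-hexadecyl-4,6-dimethyl-4-(triethylsilyloxy)-1,2-dioxane
Conditions: KO2CN=NCO2K (excess), AcOH (slow addition), pyridine/CH2Cl2, 0 °C → rt
Reagents that add atoms: none
Why: Diimide reduction: diimide generated in the flask delivers H2 to the alkene through a concerted cyclic transfer and leaves the O–O bond alone, which catalytic hydrogenation would cleave.

**Step 8**
Reactants: 14 (4S,6R)-6-hexadecyl-4,6-dimethyl-4-(triethylsilyloxy)-1,2-dioxane
Product: 15 (4S,6R)-6-hexadecyl-4,6-dimethyl-1,2-dioxan-4-ol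
Conditions: HF·pyridine, THF/pyridine, 0 °C → rt
Reagents that add atoms: none
Why: Fluoride-driven Si–O cleavage in a buffered acidic medium, chosen over basic fluoride so that neither a free β-peroxy alkoxide (Grob-type fragmentation) nor α-peroxy deprotonation (Kornblum–DeLaMare) is provoked.

**Step 9**
Reactants: 15 (4S,6R)-6-hexadecyl-4,6-dimethyl-1,2-dioxan-4-ol
Product: 16 (4S,6R)-6-hexadecyl-4,6-dimethyl-1,2-dioxan-4-yl bromoacetate
Conditions: BrCH2COBr (2 equiv), PhNMe2 (3 equiv), CH2Cl2, 0 °C → rt
Reagents that add atoms: bromoacetyl bromide BrCC(=O)Br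
Why: O-Acylation of the hindered tertiary alcohol with a small, very reactive acyl bromide and a non-nucleophilic aniline base as HBr scavenger, the classical preparation of tert-alkyl bromoacetates; the C4–O bond is not broken.

**Step 10**
Reactants: 16 (4S,6R)-6-hexadecyl-4,6-dimethyl-1,2-dioxan-4-yl bromoacetate
Product: 18 (4S,6R)-6-hexadecyl-4,6-dimethyl-1,2-dioxan-4-yl diazoacetate, via ditosylhydrazinoacetate 17 (not isolated)
Conditions: TsNHNHTs (2 equiv), DBU (5 equiv), THF, 0 °C, 20 min
Reagents that add atoms: N,N'-ditosylhydrazine Cc1ccc(cc1)S(=O)(=O)NNS(=O)(=O)c1ccc(C)cc1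
Why: Diazo ester synthesis from a bromoacetate: the ditosylhydrazine anion is N-alkylated (SN2) and two base-induced sulfinate eliminations then give the diazoacetate within minutes at 0 °C, a short exposure to DBU that an unactivated dialkyl peroxide should survive.

**Step 11**
Reactants: 18 (4S,6R)-6-hexadecyl-4,6-dimethyl-1,2-dioxan-4-yl diazoacetate
Product: 19 (1S,4R,6S)-4-hexadecyl-4,6-dimethyl-2,3,7-trioxabicyclo[4.3.0]nonan-8-one (the target; 3S,4S,6R in the locants used here)
Conditions: Rh2(OAc)4 (2 mol%), CH2Cl2, 40 °C, slow addition of 18 (syringe pump, ca. 0.01 M)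
Reagents that add atoms: none
Why: Proposed new method: loss of N2 on the dirhodium catalyst should give an electrophilic metal-bound carbene whose carbon (C2) attacks the C3–H bond through a three-centre, hydride-transfer-like transition state, forming C2–C3 with retention at C3, the α-peroxy oxygen stabilising the positive charge that builds up at C3 much as an ether oxygen does. The closest known reaction type is the Rh(II)-catalysed 1,5 C–H insertion of alkyl diazoacetates to γ-butyrolactones, which is favoured at C–H bonds next to ether oxygen (for example in 1,3-dioxan-5-yl diazoacetates) but has not been run next to an O–O bond. The γ-lactone closes by C–C bond formation through a five-membered cyclic transition state and is annulated to the dioxane across C3–C4. The new C3 centre is controlled by C4: in the chair with both methyl groups equatorial the ester oxygen is axial, only the equatorial C3–H on its own face is gauche to it and within reach, and insertion there gives the cis fusion (3S). The step needs site selectivity for C3–H over the C5 methylene and the C4 methyl, which should follow from activation by the adjacent peroxide oxygen, from shielding of C5 between two quaternary carbons and from the low reactivity of primary C–H. Weakly basic peroxide oxygens should form ylides less readily than ethers, and the acetate catalyst is too hard to oxidise to reduce the O–O bond.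

**Compound list**
1 | (R)-2-methylglycidol | C[C@@]1(CO)CO1 | starting material
2 | isopropenylmagnesium bromide | CC(=C)[Mg]Br | starting material
3 | (2S)-2,4-dimethylpent-4-ene-1,2-diol | C[C@@](O)(CO)CC(C)=C | intermediate
4 | (2S)-2-hydroxy-2,4-dimethylpent-4-en-1-yl 4-methylbenzenesulfonate (not isolated) | C[C@@](O)(COS(=O)(=O)c1ccc(C)cc1)CC(C)=C | intermediate
5 | (2S)-2-methyl-2-(2-methylprop-2-en-1-yl)oxirane | C[C@]1(CC(C)=C)CO1 | intermediate
6 | (2S)-2-(2-hydroperoxy-2-methoxypropyl)-2-methyloxirane, ketal epimers (not isolated) | COC(C)(OO)C[C@@]1(C)CO1 | intermediate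
7 | (4S)-6-methoxy-4,6-dimethyl-1,2-dioxan-4-ol, C6 epimers | COC1(C)C[C@](C)(O)COO1 | intermediate
8 | (4S)-6-methoxy-4,6-dimethyl-4-(triethylsilyloxy)-1,2-dioxane, C6 epimers | COC1(C)C[C@](C)(O[Si](CC)(CC)CC)COO1 | intermediate
9 | allyltrimethylsilane | C=CC[Si](C)(C)C | starting material
10 | (4S)-4,6-dimethyl-4-(triethylsilyloxy)-1,2-dioxan-6-ylium, drawn as the O1=C6 peroxycarbenium form (not isolated) | CC1=[O+]OC[C@@](C)(O[Si](CC)(CC)CC)C1 | intermediate
11 | (4S,6R)-6-allyl-4,6-dimethyl-4-(triethylsilyloxy)-1,2-dioxane | C=CC[C@]1(C)C[C@](C)(O[Si](CC)(CC)CC)COO1 | intermediate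
12 | 1-pentadecene | C=CCCCCCCCCCCCCC | starting material
13 | (4S,6R)-6-(hexadec-2-en-1-yl)-4,6-dimethyl-4-(triethylsilyloxy)-1,2-dioxane, E/Z mixture | CCCCCCCCCCCCCC=CC[C@]1(C)C[C@](C)(O[Si](CC)(CC)CC)COO1 | intermediate
14 | (4S,6R)-6-hexadecyl-4,6-dimethyl-4-(triethylsilyloxy)-1,2-dioxane | CCCCCCCCCCCCCCCC[C@]1(C)C[C@](C)(O[Si](CC)(CC)CC)COO1 | intermediate
15 | (4S,6R)-6-hexadecyl-4,6-dimethyl-1,2-dioxan-4-ol | CCCCCCCCCCCCCCCC[C@]1(C)C[C@](C)(O)COO1 | intermediate
16 | (4S,6R)-6-hexadecyl-4,6-dimethyl-1,2-dioxan-4-yl bromoacetate | CCCCCCCCCCCCCCCC[C@]1(C)C[C@](C)(OC(=O)CBr)COO1 | intermediate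
17 | (4S,6R)-6-hexadecyl-4,6-dimethyl-1,2-dioxan-4-yl [1,2-bis(4-methylphenylsulfonyl)hydrazinyl]acetate (not isolated) | CCCCCCCCCCCCCCCC[C@]1(C)C[C@](C)(OC(=O)CN(NS(=O)(=O)c2ccc(C)cc2)S(=O)(=O)c2ccc(C)cc2)COO1 | intermediate
18 | (4S,6R)-6-hexadecyl-4,6-dimethyl-1,2-dioxan-4-yl diazoacetate | CCCCCCCCCCCCCCCC[C@]1(C)C[C@](C)(OC(=O)C=[N+]=[N-])COO1 | intermediate
19 | (1S,4R,6S)-4-hexadecyl-4,6-dimethyl-2,3,7-trioxabicyclo[4.3.0]nonan-8-one, cis-fused | CCCCCCCCCCCCCCCC[C@]1(C)C[C@]2(C)OC(=O)C[C@@H]2OO1 | target

**Step count.** Total: 11 steps. Longest linear sequence: 11 steps, from 1; compounds 2, 9 and 12 enter as purchased partners.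

**Steps most likely to fail**

1. Step 11 (C–H insertion next to the peroxide). The carbene may instead add to a peroxide oxygen (ylide formation and O–O scission), dimerise or insert at the C5 methylene, and the metal may attack the O–O bond.
 - Fallback, known chemistry without C–H insertion: it sets out from diol 3 and comes back at target 19.
 - Parikh–Doering oxidation of the primary alcohol of 3 (SO3·pyridine, DMSO, iPr2NEt) should give (2S)-2-hydroxy-2,4-dimethylpent-4-enal F1.
 - Ketenylidene(triphenyl)phosphorane (toluene, reflux) acylates the tertiary hydroxyl and closes by intramolecular Wittig reaction to (5S)-5-methyl-5-(2-methylprop-2-en-1-yl)furan-2(5H)-one F2, which already holds C1–C4.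
 - Ozonolysis of the electron-rich side-chain alkene in methanol gives (5S)-5-(2-hydroperoxy-2-methoxypropyl)-5-methylfuran-2(5H)-one F3.
 - Amine-catalysed intramolecular oxa-Michael addition of the hydroperoxide to the butenolide (Et2NH, CF3CH2OH) closes the dioxane as cis-fused (1S,6S)-4-methoxy-4,6-dimethyl-2,3,7-trioxabicyclo[4.3.0]nonan-8-one F4; this is the established way to the peroxylactone skeleton.
 - SnCl4 and 9 then give (1S,4R,6S)-4-allyl-4,6-dimethyl-2,3,7-trioxabicyclo[4.3.0]nonan-8-one F5, the allyl group again being expected on the face of the C4 oxygen.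
 - Cross-metathesis with 12 gives (1S,4R,6S)-4-(hexadec-2-en-1-yl)-4,6-dimethyl-2,3,7-trioxabicyclo[4.3.0]nonan-8-one F6, and diimide reduction as in step 7 gives 19.

2. Step 3 (ring closure onto the epoxide). The peroxy anion may close in the 5-exo sense at the quaternary epoxide carbon, or close so slowly that the hydroperoxy ketal decomposes.
 - Fallback: from epoxide 5, back at 7. The O2–C3 bond is made intermolecularly and the ring is closed by ketalisation, which can only give the six-membered ring.
 - Base-catalysed opening of 5 at its CH2 by 2-methoxyprop-2-yl hydroperoxide (from ozonolysis of 2,3-dimethylbut-2-ene in methanol; KOH cat., 40 °C) gives (2S)-1-[(2-methoxypropan-2-yl)peroxy]-2,4-dimethylpent-4-en-2-ol F7.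
 - Ozonolysis in CH2Cl2 with Me2S work-up gives (4S)-4-hydroxy-5-[(2-methoxypropan-2-yl)peroxy]-4-methylpentan-2-one F8.
 - TsOH (cat.) in methanol passes the ketal protecting group to the solvent; the freed primary hydroperoxide adds to the ketone and the hemiketal is methylated to 7.

3. Step 5 (allylation at C6). Facial selectivity in the capture of the peroxycarbenium ion may be poor, or the silyl ether may be lost under the Lewis acid.
 - Fallback: from 7, back at 15. The allyl group is delivered from the C4 oxygen itself, which can reach only the syn face of C6.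
 - Silylation of 7 with allylchlorodimethylsilane and imidazole gives (4S)-4-{[dimethyl(prop-2-en-1-yl)silyl]oxy}-6-methoxy-4,6-dimethyl-1,2-dioxane F9.
 - TMSOTf (cat.), CH2Cl2, −78 °C ionises the ketal and the tethered allylsilane transfers its allyl group to C6 (silicon-tethered intramolecular allylation, as used for β-silyloxy aldehydes); HF·pyridine work-up gives (4S,6R)-6-allyl-4,6-dimethyl-1,2-dioxan-4-ol F10.
 - Cross-metathesis with 12 gives (4S,6R)-6-(hexadec-2-en-1-yl)-4,6-dimethyl-1,2-dioxan-4-ol F11, and diimide reduction gives 15; this also spares steps 4 and 8.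

**Further compounds**
F1 | step 11 | (2S)-2-hydroxy-2,4-dimethylpent-4-enal | C[C@@](O)(C=O)CC(C)=C
F2 | step 11 | (5S)-5-methyl-5-(2-methylprop-2-en-1-yl)furan-2(5H)-one | C[C@]1(CC(C)=C)C=CC(=O)O1
F3 | step 11 | (5S)-5-(2-hydroperoxy-2-methoxypropyl)-5-methylfuran-2(5H)-one, ketal epimers | COC(C)(OO)C[C@@]1(C)C=CC(=O)O1
F4 | step 11 | (1S,6S)-4-methoxy-4,6-dimethyl-2,3,7-trioxabicyclo[4.3.0]nonan-8-one, ketal epimers | COC1(C)C[C@]2(C)OC(=O)C[C@@H]2OO1
F5 | step 11 | (1S,4R,6S)-4-allyl-4,6-dimethyl-2,3,7-trioxabicyclo[4.3.0]nonan-8-one | C=CC[C@]1(C)C[C@]2(C)OC(=O)C[C@@H]2OO1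
F6 | step 11 | (1S,4R,6S)-4-(hexadec-2-en-1-yl)-4,6-dimethyl-2,3,7-trioxabicyclo[4.3.0]nonan-8-one, E/Z mixture | CCCCCCCCCCCCCC=CC[C@]1(C)C[C@]2(C)OC(=O)C[C@@H]2OO1
F7 | step 3 | (2S)-1-[(2-methoxypropan-2-yl)peroxy]-2,4-dimethylpent-4-en-2-ol | C[C@@](O)(COOC(C)(C)OC)CC(C)=C
F8 | step 3 | (4S)-4-hydroxy-5-[(2-methoxypropan-2-yl)peroxy]-4-methylpentan-2-one | C[C@@](O)(COOC(C)(C)OC)CC(C)=O
F9 | step 5 | (4S)-4-{[dimethyl(prop-2-en-1-yl)silyl]oxy}-6-methoxy-4,6-dimethyl-1,2-dioxane, C6 epimers | COC1(C)C[C@](C)(O[Si](C)(C)CC=C)COO1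
F10 | step 5 | (4S,6R)-6-allyl-4,6-dimethyl-1,2-dioxan-4-ol | C=CC[C@]1(C)C[C@](C)(O)COO1
F11 | step 5 | (4S,6R)-6-(hexadec-2-en-1-yl)-4,6-dimethyl-1,2-dioxan-4-ol, E/Z mixture | CCCCCCCCCCCCCC=CC[C@]1(C)C[C@](C)(O)COO1
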